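**Plan**

- Ring A has three adjacent C–Br carbons (C3–C5), one C–H (C2) and the vicinal pair C1–OH / C6–OAr. With a carboxyl group put back on C2, ring A is cut at C5–C6 and C1–C2.
- The four-carbon unit C2–C5 is then methyl 3,4,5-tribromothiophene-2-carboxylate 1,1-dioxide, with SO2 as the departing bridge. C1 and C6, with both oxygens and ring B, are the ketene bis(trimethylsilyl) acetal of (2-bromophenoxy)acetic acid.
- Forward: tetrabromothiophene → ester → sulfone; the acid → ketene acetal; one cycloaddition / SO2 extrusion / aromatization builds ring A onto the intact ring B; ester cleavage and protodecarboxylation finish.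
- The target has no stereocentre. The sp3 centres formed in the cycloaddition are erased on aromatization, and the only selectivity needed is regiochemical, set by the ester.

Key step: step 4

Remark on the chemistry: tetrabromothiophene and (2-bromophenoxy)acetic acid are taken as purchasable. The diene carries a methyl ester on the carbon that ends as C2–H, because without it the nucleophilic carbon of the ketene acetal is expected to attack the unsubstituted sulfone terminus and give the isomeric phenol.

**Step 1**
Reactants: 1 tetrabromothiophene
Product: 3 methyl 3,4,5-tribromothiophene-2-carboxylate, via 3,4,5-tribromo-2-thienyllithium 2 (not isolated)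
Conditions: n-BuLi (1.0 equiv), THF, −78 °C; then ClCO2Me (3 equiv), −78 °C → rt
Reagents that add atoms: methyl chloroformate, COC(=O)Cl
Why: Bromine–lithium exchange of tetrabromothiophene is selective for an alpha position, where the carbanion next to sulfur is best stabilized, and the thienyllithium is acylated by excess chloroformate (halogen–metal exchange followed by acylation of an organolithium).

**Step 2**
Reactants: 3 methyl 3,4,5-tribromothiophene-2-carboxylate
Product: 5 methyl 3,4,5-tribromothiophene-2-carboxylate 1,1-dioxide, via thiophene 1-oxide 4 (not isolated)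
Conditions: H2O2·urea, (CF3CO)2O, MeCN, 0 °C → rt
Reagents that add atoms: urea–hydrogen peroxide, NC(N)=O.OO
Why: Peroxytrifluoroacetic acid made in the flask is the established oxidant for taking halogen- and acceptor-substituted thiophenes to their 1,1-dioxides (S-oxidation by a peracid), and the fully substituted ring should not undergo the Diels–Alder dimerization that destroys less substituted thiophene dioxides.

**Step 3**
Reactants: 6 (2-bromophenoxy)acetic acid
Product: 9 1-bromo-2-[2,2-bis(trimethylsilyloxy)ethenyloxy]benzene, via trimethylsilyl ester 7 (not isolated), via lithium enolate 8 (not isolated)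
Conditions: LiN(SiMe3)2 (1.05 equiv), Me3SiCl, THF, 0 °C → rt; then LiN(SiMe3)2 (1.1 equiv), −78 °C; Me3SiCl, −78 °C → rt
Reagents that add atoms: chlorotrimethylsilane, C[Si](C)(C)Cl
Why: The carboxylate is silylated, the alpha proton of the silyl ester (acidified by the aryloxy group) is removed by the amide base and the enolate is trapped on oxygen (ketene bis-silyl acetal formation, as for Ireland–Claisen precursors); the amide base should leave the aryl bromide alone, and two identical silyloxy groups make the alkene geometry irrelevant.

**Step 4**
Reactants: 5 methyl 3,4,5-tribromothiophene-2-carboxylate 1,1-dioxide; 9 1-bromo-2-[2,2-bis(trimethylsilyloxy)ethenyloxy]benzene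
Product: 13 methyl 2,3,4-tribromo-5-(2-bromophenoxy)-6-hydroxybenzoate, via bicyclic sulfone 10 (not isolated), via cyclohexadiene ketal 11 (not isolated), via aryl silyl ether 12 (not isolated)
Conditions: 9 (1.5 equiv), toluene, −20 °C → 60 °C, N2 sweep; then 1 M HCl, THF, rt
Reagents that add atoms: none
Why: Proposed new method: an inverse-demand Diels–Alder reaction is expected in which the nucleophilic CH(OAr) carbon of 9 bonds first to C5 of 5 (the C–Br terminus remote from the ester) and the acetal carbon then closes onto the ester-bearing C2, after which sulfone 10 extrudes SO2 cheletropically, diene 11 loses Me3SiOH across the former dienophile bond under the acid and the aryl silyl ether 12 is hydrolysed. The closest known reaction types are the addition of alkenes to tetrahalothiophene 1,1-dioxides with loss of SO2 and the annulation of 2-pyrone-3-carboxylates with 1,1-dialkoxyethenes to salicylate derivatives, which has the same orientation and the same alcohol-loss aromatization. Ring A is closed by an intermolecular [4+2] cycloaddition that makes both new ring bonds (target C5–C6 and C1–C2) inside the bridged sulfone, and the carbocycle is set free by the SO2 extrusion. The sp3 centres of 10 and 11 are transient and vanish on aromatization, so no configuration needs control. The step needs regioselectivity, which the ester should secure because attack at the far terminus places the developing negative charge on the carbon flanked by ester and sulfone, and it needs the aryloxy group to survive aromatization, which holds because the aryloxy carbon has no hydrogen-bearing neighbour and two identical silyl groups let either ketal oxygen end as the phenol. Toluene is chosen to disfavour a zwitterionic addition–elimination at the C–Br carbons.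

**Step 5**
Reactants: 13 methyl 2,3,4-tribromo-5-(2-bromophenoxy)-6-hydroxybenzoate
Product: 14 2,3,4-tribromo-5-(2-bromophenoxy)-6-hydroxybenzoic acid
Conditions: NaOH, MeOH/H2O, 70 °C; then 1 M HCl
Reagents that add atoms: sodium hydroxide, [Na+].[OH-]
Why: Saponification of a salicylate ester, helped by the neighbouring phenoxide acting as an internal general base; the ring is a dianion under these conditions, so hydroxide should not displace the ring bromines.

**Step 6**
Reactants: 14 2,3,4-tribromo-5-(2-bromophenoxy)-6-hydroxybenzoic acid
Product: 15 3,4,5-tribromo-2-(2-bromophenoxy)phenol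
Conditions: Ag2CO3 (10 mol %), AcOH (cat.), DMSO, 120 °C
Reagents that add atoms: none
Why: Silver-catalysed protodecarboxylation of an ortho,ortho-disubstituted benzoic acid, in which the twisted carboxylate loses CO2 to an aryl–silver species that acetic acid protonates; silver should not insert into the aryl bromides.

**Compound list**

1 | tetrabromothiophene | Brc1sc(Br)c(Br)c1Br | starting material
2 | 3,4,5-tribromo-2-thienyllithium | [Li]c1sc(Br)c(Br)c1Br | intermediate
3 | methyl 3,4,5-tribromothiophene-2-carboxylate | COC(=O)c1sc(Br)c(Br)c1Br | intermediate
4 | methyl 3,4,5-tribromothiophene-2-carboxylate 1-oxide (racemic at sulfur) | COC(=O)C1=C(Br)C(Br)=C(Br)S1=O | intermediate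
5 | methyl 3,4,5-tribromothiophene-2-carboxylate 1,1-dioxide | COC(=O)C1=C(Br)C(Br)=C(Br)S1(=O)=O | intermediate
6 | (2-bromophenoxy)acetic acid | OC(=O)COc1ccccc1Br | starting material
7 | trimethylsilyl (2-bromophenoxy)acetate | C[Si](C)(C)OC(=O)COc1ccccc1Br | intermediate
8 | lithium enolate of 7 (geometry not defined) | [Li]OC(O[Si](C)(C)C)=COc1ccccc1Br | intermediate
9 | 1-bromo-2-[2,2-bis(trimethylsilyloxy)ethenyloxy]benzene | C[Si](C)(C)OC(O[Si](C)(C)C)=COc1ccccc1Br | intermediate
10 | methyl 4,5,6-tribromo-3-(2-bromophenoxy)-2,2-bis(trimethylsilyloxy)-7-thiabicyclo[2.2.1]hept-5-ene-1-carboxylate 7,7-dioxide (racemic, endo/exo mixture at C3) | COC(=O)C12C(Br)=C(Br)C(Br)(C(Oc3ccccc3Br)C1(O[Si](C)(C)C)O[Si](C)(C)C)S2(=O)=O | intermediate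
11 | methyl 2,3,4-tribromo-5-(2-bromophenoxy)-6,6-bis(trimethylsilyloxy)cyclohexa-1,3-diene-1-carboxylate (racemic) | COC(=O)C1=C(Br)C(Br)=C(Br)C(Oc2ccccc2Br)C1(O[Si](C)(C)C)O[Si](C)(C)C | intermediate
12 | methyl 2,3,4-tribromo-5-(2-bromophenoxy)-6-(trimethylsilyloxy)benzoate | COC(=O)c1c(Br)c(Br)c(Br)c(Oc2ccccc2Br)c1O[Si](C)(C)C | intermediate
13 | methyl 2,3,4-tribromo-5-(2-bromophenoxy)-6-hydroxybenzoate | COC(=O)c1c(Br)c(Br)c(Br)c(Oc2ccccc2Br)c1O | intermediate
14 | 2,3,4-tribromo-5-(2-bromophenoxy)-6-hydroxybenzoic acid | OC(=O)c1c(Br)c(Br)c(Br)c(Oc2ccccc2Br)c1O | intermediate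
15 | 3,4,5-tribromo-2-(2-bromophenoxy)phenol | Oc1cc(Br)c(Br)c(Br)c1Oc1ccccc1Br | target

**Step count**

Total steps: 6. Longest linear sequence: 5 steps (steps 1, 2, 4, 5, 6).

**Steps most likely to fail**

Step 4. The ketene acetal may add in a stepwise, zwitterionic manner, and the intermediate may expel bromide or transfer silicon instead of closing the ring. It may also add at an internal carbon of the diene, and liberated SO2 may consume ketene acetal. The fallback uses known chemistry, sets out from 5 and comes back at 13. The symmetric, electron-rich alkyne di-tert-butoxyethyne is added to 5; alkynes are established partners of halothiophene dioxides, the adduct losing SO2 at once, and no regiochemical question arises. This should give methyl 2,3,4-tribromo-5,6-di-tert-butoxybenzoate F1. CF3CO2H in CH2Cl2 removes both tert-butyl groups to give methyl 2,3,4-tribromo-5,6-dihydroxybenzoate F2. Its 6-hydroxyl is tied to the ester carbonyl by a hydrogen bond, so one equivalent of K2CO3 ionizes the more acidic 5-hydroxyl next to bromine. That phenoxide is arylated without metal by (2-bromophenyl)(2,4,6-trimethoxyphenyl)iodonium 4-methylbenzenesulfonate F3, which is made in one flask from 1-bromo-2-iodobenzene, mCPBA, TsOH and 1,3,5-trimethoxybenzene. The product is 13, and steps 5 and 6 follow unchanged.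

Step 2. S-oxidation of a thiophene deactivated by three bromines and an ester may not start, or may stall at the S-oxide, where self-condensation competes. The fallback changes the control group, sets out from 1 and comes back at 15. The lithium species 2 is quenched with Me3SiCl to give 2,3,4-tribromo-5-(trimethylsilyl)thiophene F4. Silylated thiophenes are oxidized by mCPBA in hot 1,2-dichloroethane, which should give 2,3,4-tribromo-5-(trimethylsilyl)thiophene 1,1-dioxide F5. Cycloaddition with 9 under the conditions of step 4 then relies on the bulk of silicon, no longer on an acceptor, to send the nucleophilic carbon to the C–Br terminus. It should give 3,4,5-tribromo-2-(2-bromophenoxy)-6-(trimethylsilyl)phenol F6. Ipso-protodesilylation ortho to the hydroxyl with CF3CO2H in CH2Cl2 then delivers 15 without steps 5 and 6.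

Step 6. Loss of CO2 from an acid on an electron-poor ring may be slow, and long heating with silver may erode the C–Br bonds. The fallback sets out from 14 and comes back at 15. Ipso-iododecarboxylation with I2 and K3PO4 in MeCN, an electrophilic substitution typical of salicylic acids, should give 3,4,5-tribromo-2-(2-bromophenoxy)-6-iodophenol F7. Treatment with i-PrMgCl·LiCl (2.1 equiv, THF, −40 °C) deprotonates the phenol and exchanges iodine much faster than bromine. A cold quench with aqueous NH4Cl, before the ortho-bromoaryl magnesium species can eliminate, gives 15.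

**Further compounds**

F1 | step 4 | methyl 2,3,4-tribromo-5,6-di-tert-butoxybenzoate | COC(=O)c1c(Br)c(Br)c(Br)c(OC(C)(C)C)c1OC(C)(C)C
F2 | step 4 | methyl 2,3,4-tribromo-5,6-dihydroxybenzoate | COC(=O)c1c(Br)c(Br)c(Br)c(O)c1O
F3 | step 4 | (2-bromophenyl)(2,4,6-trimethoxyphenyl)iodonium 4-methylbenzenesulfonate | COc1cc(OC)c([I+]c2ccccc2Br)c(OC)c1.Cc1ccc(cc1)S([O-])(=O)=O
F4 | step 2 | 2,3,4-tribromo-5-(trimethylsilyl)thiophene | C[Si](C)(C)c1sc(Br)c(Br)c1Br
F5 | step 2 | 2,3,4-tribromo-5-(trimethylsilyl)thiophene 1,1-dioxide | C[Si](C)(C)C1=C(Br)C(Br)=C(Br)S1(=O)=O
F6 | step 2 | 3,4,5-tribromo-2-(2-bromophenoxy)-6-(trimethylsilyl)phenol | C[Si](C)(C)c1c(O)c(Oc2ccccc2Br)c(Br)c(Br)c1Br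
F7 | step 6 | 3,4,5-tribromo-2-(2-bromophenoxy)-6-iodophenol | Oc1c(I)c(Br)c(Br)c(Br)c1Oc1ccccc1Br
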